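**Plan**
- Retrosynthesis: the C6–C1′ bond (ring to alkenyl chain) is cut first. Then O2–C3 and C3–C4 of the 1,2-dioxane are cut together, giving a hydroperoxy ketal that carries an (E)-allylsilane and a C3 aldehyde acetal. The side chain is cut at C1′–B, C2′–ethyl, C3′–alkyne and the C4′ ethyl branch.
- Enabling feature: in the ring O1–O2–C3–C4–C5–C6 the bond C3–C4 joins the two adjacent trans stereocentres. Once O2–C3 and C3–C4 are cut, C3 is a plain aldehyde carbon and C4 the γ-carbon of an allylsilane.
- Forward: cross-metathesis, oxidation, ketalisation and perhydrolysis give the hydroperoxide. The annulation closes the only ring, the C4 vinyl group is reduced to ethyl, and the alkenyl chain (four steps from hex-1-ene) is joined last at C6.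
- Stereochemistry: C3 from the chiral counter-anion and C4 from the chair (trans). C6 from axial attack on the ring peroxycarbenium ion. C4′ from asymmetric carboalumination, and the E alkene from syn-carbocupration.

Key step: step 5

Remark: ring atoms are numbered O1–O2–C3–C4–C5–C6 and side-chain atoms C1′–C8′ from the ring; the antipodes of the two chiral catalysts (steps 5 and 7) are those expected to give the stated configurations, and the mirror-image catalyst would be taken if a first run showed the opposite sense.

**Step 1**
Reactants: 1 hex-5-en-3-ol; 2 allyltrimethylsilane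
Product: 3 (5E)-7-(trimethylsilyl)hept-5-en-3-ol
Conditions: second-generation Grubbs catalyst (H2IMes)(PCy3)Cl2Ru=CHPh (cat.), 2 (3 equiv), CH2Cl2, 40 °C; E isomer enriched on AgNO3-doped silica if needed
Reagents that add atoms: none
Why: Olefin cross-metathesis of two unhindered terminal alkenes, driven by loss of ethene and run with excess allylsilane, should give the allylsilane with the E isomer predominating under thermodynamic control.

**Step 2**
Reactants: 3 (5E)-7-(trimethylsilyl)hept-5-en-3-ol
Product: 4 (5E)-7-(trimethylsilyl)hept-5-en-3-one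
Conditions: Dess–Martin periodinane, pyridine, CH2Cl2, 0 °C to rt
Reagents that add atoms: none
Why: Dess–Martin oxidation of a secondary alcohol under buffered, non-basic conditions should leave the allylsilane intact and the β,γ-double bond out of conjugation.

**Step 3**
Reactants: 4 (5E)-7-(trimethylsilyl)hept-5-en-3-one
Product: 5 [(2E)-5,5-dimethoxyhept-2-en-1-yl]trimethylsilane
Conditions: HC(OMe)3, MeOH, pyridinium p-toluenesulfonate (cat.), rt
Reagents that add atoms: trimethyl orthoformate, COC(OC)OC; methanol, CO
Why: Acid-catalysed ketalisation with the orthoformate as water scavenger; the pyridinium salt is too weak an acid to protodesilylate the allylsilane.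

**Step 4**
Reactants: 5 [(2E)-5,5-dimethoxyhept-2-en-1-yl]trimethylsilane
Product: 6 [(2E)-5-hydroperoxy-5-methoxyhept-2-en-1-yl]trimethylsilane (racemic)
Conditions: anhydrous H2O2 in Et2O (excess), camphorsulfonic acid (cat.), 0 °C, short contact time; NaHCO3 quench
Reagents that add atoms: hydrogen peroxide, OO
Why: Perhydrolysis of a ketal (acid-catalysed acetal exchange through the oxocarbenium ion) replaces one methoxy group by hydroperoxide and is held at mono-exchange by low temperature and short time; the ketal centre forms racemic, which does not matter.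

**Step 5**
Reactants: 6 [(2E)-5-hydroperoxy-5-methoxyhept-2-en-1-yl]trimethylsilane; 7 methyl 3,3-dimethoxypropanoate
Product: 9 methyl 2-[(3S,4S)-4-ethenyl-6-ethyl-6-methoxy-1,2-dioxan-3-yl]acetate (both C6 epimers), via mixed peroxyacetal 8 (not isolated)
Conditions: chiral N-triflyl imidodiphosphorimidate (IDPi) Brønsted acid built from two 3,3′-diaryl-BINOL units (5 mol%, antipode giving 3S,4S), 7 (1.5 equiv), CH2Cl2/cyclohexane, −40 °C
Reagents that add atoms: none
Why: Proposed new method: acid-catalysed acetal exchange joins 6 and 7 to peroxyacetal 8, loss of methanol gives the (E)-peroxycarbenium ion at C3 as an ion pair with the confined chiral anion, the γ-carbon of the allylsilane (C4) adds to it in an anti SE2′ fashion, and the Me3Si group passes to methanol so that the acid is regenerated. The closest known reactions are the Lewis-acid-promoted racemic intramolecular Hosomi–Sakurai capture of peroxycarbenium ions to 1,2-dioxanes and the imidodiphosphorimidate-catalysed Prins and Hosomi–Sakurai reactions of oxocarbenium ions. The 1,2-dioxane closes by C3–C4 bond formation in a six-membered chair, endo with respect to the O2=C3 cation and exo with respect to the allylsilane double bond, which remains as the C4 vinyl group. C3 is set by the anion, which shields one enantioface of the cation; C4 follows from the chair, in which the C3 acetate arm and the C4 alkene both sit equatorial (trans), an arrangement the E geometry of the allylsilane supports. The step needs enantioface selection at C3, trans diastereoselection and reaction at C3 in preference to C6; the first rests on the catalyst, the second on the chair, and the third on the fact that the cation from the C6 ketal has no carbon nucleophile in reach (C4 would close a three-membered ring) and only returns to the ketal, so C6 is obtained as both epimers.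

**Step 6**
Reactants: 9 methyl 2-[(3S,4S)-4-ethenyl-6-ethyl-6-methoxy-1,2-dioxan-3-yl]acetate
Product: 10 methyl 2-[(3S,4R)-4,6-diethyl-6-methoxy-1,2-dioxan-3-yl]acetate (both C6 epimers)
Conditions: KO2CN=NCO2K, AcOH, MeOH/CH2Cl2, 0 °C to rt
Reagents that add atoms: none
Why: Diimide reduction transfers H2 to the monosubstituted vinyl group in a concerted syn fashion and is the standard way to saturate an alkene without cleaving a peroxide bond; no stereocentre is formed, and the C4 descriptor changes from S to R only through the priority rules.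

**Step 7**
Reactants: 11 hex-1-ene
Product: 13 (3S)-3-(iodomethyl)heptane, via diethyl[(2S)-2-ethylhexyl]alumane 12 (not isolated)
Conditions: Et3Al, bis(1-neomenthylindenyl)zirconium dichloride (+)-(NMI)2ZrCl2 (5 mol%), CH2Cl2, 0 °C to rt; then I2, THF, 0 °C
Reagents that add atoms: triethylaluminium, CC[Al](CC)CC; iodine, II
Why: Zirconium-catalysed asymmetric carboalumination (ZACA reaction) adds ethyl to C2 and aluminium to C1 of the terminal alkene, the chiral zirconocene selecting the alkene face and so setting the S centre, and iodinolysis of the primary C–Al bond gives the iodide without touching that centre.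

**Step 8**
Reactants: 13 (3S)-3-(iodomethyl)heptane
Product: 14 (4S)-4-ethyloct-1-yne
Conditions: LiC≡CH·H2NCH2CH2NH2, DMSO, rt
Reagents that add atoms: lithium acetylide (ethylenediamine complex), [Li]C#C
Why: SN2 alkylation of lithium acetylide by a primary iodide in DMSO; the stereocentre is β to the reacting carbon and is not affected.

**Step 9**
Reactants: 14 (4S)-4-ethyloct-1-yne
Product: 16 (1E,4S)-2,4-diethyl-1-iodooct-1-ene, via alkenylcopper 15 (not isolated)
Conditions: EtMgBr, CuBr·SMe2, Et2O/Me2S, −45 °C; 14, −25 °C; then I2, THF, −50 to 0 °C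
Reagents that add atoms: ethylmagnesium bromide, CC[Mg]Br; iodine, II
Why: Normant carbocupration: EtCu·MgBr2 adds syn across the terminal alkyne with copper on C1 and ethyl on C2, and iodinolysis with retention gives the E iodide in which iodine is cis to the new ethyl group.

**Step 10**
Reactants: 16 (1E,4S)-2,4-diethyl-1-iodooct-1-ene
Product: 19 potassium [(1E,4S)-2,4-diethyloct-1-en-1-yl]trifluoroborate, via alkenyllithium 17 (not isolated), via lithium alkenyltriisopropoxyborate 18 (not isolated)
Conditions: t-BuLi (2 equiv), Et2O, −78 °C; B(OiPr)3, −78 °C to rt; aq. KHF2, MeOH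
Reagents that add atoms: triisopropyl borate, CC(C)OB(OC(C)C)OC(C)C; potassium hydrogen difluoride, [K+].F[H-]F
Why: Iodine–lithium exchange with retention of alkene geometry, borylation of the alkenyllithium and fluoride exchange with KHF2 is the standard route to potassium alkenyltrifluoroborates.

**Step 11**
Reactants: 10 methyl 2-[(3S,4R)-4,6-diethyl-6-methoxy-1,2-dioxan-3-yl]acetate; 19 potassium [(1E,4S)-2,4-diethyloct-1-en-1-yl]trifluoroborate
Product: 21 methyl 2-[(3S,4R,6S)-6-[(1E,4S)-2,4-diethyloct-1-en-1-yl]-4,6-diethyl-1,2-dioxan-3-yl]acetate, via alkenyldifluoroborane 20 (not isolated)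
Conditions: BF3·OEt2 (2 equiv), 19 (2 equiv), CH2Cl2/MeCN, −78 to −20 °C
Reagents that add atoms: none
Why: Proposed new method: BF3 takes fluoride from 19 to give the Lewis-acidic alkenyldifluoroborane 20, which ionises the C6 methoxy group of either epimer of 10 to one tertiary peroxycarbenium ion paired with the alkenyl(methoxy)difluoroborate, whose boron-bearing carbon attacks C6 (ipso substitution through a tertiary β-boryl cation, E geometry retained) along the axial trajectory of the half-chair that keeps the C3 and C4 groups pseudo-equatorial, placing the alkenyl group trans to the C4 ethyl (6S); the closest known reactions are the BF3-promoted coupling of potassium alkenyltrifluoroborates with acetal-derived oxocarbenium ions and the Lewis-acid substitution of 3-alkoxy-1,2-dioxanes by allylsilanes and silyl enol ethers via peroxycarbenium ions.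

**Compound list**
1 | hex-5-en-3-ol (racemic) | CCC(O)CC=C | starting material
2 | allyltrimethylsilane | C=CC[Si](C)(C)C | starting material
3 | (5E)-7-(trimethylsilyl)hept-5-en-3-ol | CCC(O)C/C=C/C[Si](C)(C)C | intermediate
4 | (5E)-7-(trimethylsilyl)hept-5-en-3-one | CCC(=O)C/C=C/C[Si](C)(C)C | intermediate
5 | [(2E)-5,5-dimethoxyhept-2-en-1-yl]trimethylsilane | CCC(OC)(OC)C/C=C/C[Si](C)(C)C | intermediate
6 | [(2E)-5-hydroperoxy-5-methoxyhept-2-en-1-yl]trimethylsilane (racemic) | CCC(OC)(OO)C/C=C/C[Si](C)(C)C | intermediate
7 | methyl 3,3-dimethoxypropanoate | COC(OC)CC(=O)OC | starting material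
8 | methyl 3-methoxy-3-{[(5E)-3-methoxy-7-(trimethylsilyl)hept-5-en-3-yl]peroxy}propanoate (mixed peroxyacetal) | CCC(OC)(C/C=C/C[Si](C)(C)C)OOC(OC)CC(=O)OC | intermediate
9 | methyl 2-[(3S,4S)-4-ethenyl-6-ethyl-6-methoxy-1,2-dioxan-3-yl]acetate (both C6 epimers) | COC1(CC)C[C@@H](C=C)[C@H](CC(=O)OC)OO1 | intermediate
10 | methyl 2-[(3S,4R)-4,6-diethyl-6-methoxy-1,2-dioxan-3-yl]acetate (both C6 epimers) | COC1(CC)C[C@@H](CC)[C@H](CC(=O)OC)OO1 | intermediate
11 | hex-1-ene | C=CCCCC | starting material
12 | diethyl[(2S)-2-ethylhexyl]alumane | CCCC[C@H](CC)C[Al](CC)CC | intermediate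
13 | (3S)-3-(iodomethyl)heptane | CCCC[C@H](CC)CI | intermediate
14 | (4S)-4-ethyloct-1-yne | CCCC[C@H](CC)CC#C | intermediate
15 | [(1E,4S)-2,4-diethyloct-1-en-1-yl]copper (MgBr2 complex) | CCCC[C@H](CC)C/C(=C/[Cu])CC | intermediate
16 | (1E,4S)-2,4-diethyl-1-iodooct-1-ene | CCCC[C@H](CC)C/C(=C/I)CC | intermediate
17 | [(1E,4S)-2,4-diethyloct-1-en-1-yl]lithium | CCCC[C@H](CC)C/C(=C/[Li])CC | intermediate
18 | lithium [(1E,4S)-2,4-diethyloct-1-en-1-yl]tri(propan-2-yloxy)borate | [Li+].CCCC[C@H](CC)C/C(=C/[B-](OC(C)C)(OC(C)C)OC(C)C)CC | intermediate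
19 | potassium [(1E,4S)-2,4-diethyloct-1-en-1-yl]trifluoroborate | [K+].CCCC[C@H](CC)C/C(=C/[B-](F)(F)F)CC | intermediate
20 | [(1E,4S)-2,4-diethyloct-1-en-1-yl]difluoroborane | CCCC[C@H](CC)C/C(=C/B(F)F)CC | intermediate
21 | methyl 2-[(3S,4R,6S)-6-[(1E,4S)-2,4-diethyloct-1-en-1-yl]-4,6-diethyl-1,2-dioxan-3-yl]acetate | CCCC[C@H](CC)C/C(=C/[C@]1(CC)C[C@@H](CC)[C@H](CC(=O)OC)OO1)CC | target

**Step count**
Total: 11 steps. Longest linear sequence: 7 steps (steps 1–6 and 11); the side-chain branch is steps 7–10.

**Steps most likely to fail**

1. Step 5 (new method). The chiral anion may discriminate the two faces of the C3 peroxycarbenium ion poorly, or 6 may be consumed by ionisation at its own ketal carbon and loss of H2O2 before the C3 cation forms. Fallback, known chemistry, setting out from 6 and 7 and returning at 9: the annulation would be run without asymmetric induction under Me3SiOTf (catalytic, CH2Cl2, −78 °C). This is the established racemic Hosomi–Sakurai capture of a peroxycarbenium ion and should still give the trans ring through the same chair. It would deliver 9 together with its mirror image, methyl 2-[(3R,4R)-4-ethenyl-6-ethyl-6-methoxy-1,2-dioxan-3-yl]acetate F1. The two would be parted by preparative HPLC on a cellulose tris(3,5-dimethylphenylcarbamate) phase, and 9 re-enters at step 6.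

2. Step 11 (new method). Alkenyl transfer from boron to the hindered tertiary peroxycarbenium ion may be slower than Lewis-acid-induced fragmentation of the O–O bond, or attack may occur on both faces of C6. Fallback, known reaction types only, setting out from 10, 2 and 13 and returning at 21: the side chain would be built on the ring from a C6 aldehyde.
   - Me3SiOTf-promoted Hosomi–Sakurai allylation of the peroxyketal 10 with 2 (same axial approach) would give methyl 2-[(3S,4R,6R)-4,6-diethyl-6-(prop-2-en-1-yl)-1,2-dioxan-3-yl]acetate F2.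
   - Isomerisation with RuHCl(CO)(PPh3)3 would move the double bond and give methyl 2-[(3S,4R,6S)-4,6-diethyl-6-[(1E)-prop-1-en-1-yl]-1,2-dioxan-3-yl]acetate F3.
   - Ozonolysis (O3, CH2Cl2, −78 °C; Me2S), which dialkyl peroxides tolerate, would give methyl 2-[(3S,4R,6S)-4,6-diethyl-6-formyl-1,2-dioxan-3-yl]acetate F4.
   - Ramirez dibromo-olefination (CBr4, PPh3, 0 °C) would give methyl 2-[(3S,4R,6S)-6-(2,2-dibromoethenyl)-4,6-diethyl-1,2-dioxan-3-yl]acetate F5.
   - Zinc insertion into 13 (zinc dust, LiCl, THF) would give [(2S)-2-ethylhexyl](iodo)zinc F6. A trans-selective Negishi coupling of F5 with it (Pd(DPEphos)Cl2) would replace only the bromine trans to C6 and give methyl 2-[(3S,4R,6S)-6-[(1Z,4S)-2-bromo-4-ethyloct-1-en-1-yl]-4,6-diethyl-1,2-dioxan-3-yl]acetate F7.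
   - A second Negishi coupling with Et2Zn and Pd(t-Bu3P)2, with retention, would give 21.

3. Step 1. Low E/Z control in the cross-metathesis would carry Z-allylsilane into the annulation, where it should erode the trans preference. Fallback, setting out from 1 and returning at 3: cross-metathesis of 1 with (Z)-but-2-ene-1,4-diyl diacetate (same ruthenium catalyst) would give (2E)-5-hydroxyhept-2-en-1-yl acetate F8 as a geometric mixture. Palladium-catalysed silylation with Me3SiSiMe3 (Pd(dba)2, LiCl, DMF) would then convert both geometric isomers, through the common syn-π-allylpalladium intermediate, into the linear E-allylsilane 3.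

**Further compounds**
F1 | step 5 | methyl 2-[(3R,4R)-4-ethenyl-6-ethyl-6-methoxy-1,2-dioxan-3-yl]acetate | COC1(CC)C[C@H](C=C)[C@@H](CC(=O)OC)OO1
F2 | step 11 | methyl 2-[(3S,4R,6R)-4,6-diethyl-6-(prop-2-en-1-yl)-1,2-dioxan-3-yl]acetate | C=CC[C@]1(CC)C[C@@H](CC)[C@H](CC(=O)OC)OO1
F3 | step 11 | methyl 2-[(3S,4R,6S)-4,6-diethyl-6-[(1E)-prop-1-en-1-yl]-1,2-dioxan-3-yl]acetate | C/C=C/[C@]1(CC)C[C@@H](CC)[C@H](CC(=O)OC)OO1
F4 | step 11 | methyl 2-[(3S,4R,6S)-4,6-diethyl-6-formyl-1,2-dioxan-3-yl]acetate | O=C[C@]1(CC)C[C@@H](CC)[C@H](CC(=O)OC)OO1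
F5 | step 11 | methyl 2-[(3S,4R,6S)-6-(2,2-dibromoethenyl)-4,6-diethyl-1,2-dioxan-3-yl]acetate | BrC(Br)=C[C@]1(CC)C[C@@H](CC)[C@H](CC(=O)OC)OO1
F6 | step 11 | [(2S)-2-ethylhexyl](iodo)zinc | CCCC[C@H](CC)C[Zn]I
F7 | step 11 | methyl 2-[(3S,4R,6S)-6-[(1Z,4S)-2-bromo-4-ethyloct-1-en-1-yl]-4,6-diethyl-1,2-dioxan-3-yl]acetate | CCCC[C@H](CC)C/C(Br)=C/[C@]1(CC)C[C@@H](CC)[C@H](CC(=O)OC)OO1
F8 | step 1 | (2E)-5-hydroxyhept-2-en-1-yl acetate | CCC(O)C/C=C/COC(C)=O
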